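**Strategy.** Everything rests on reading ring C (O1–C2–C3–C3a–C7a), with ring A on C2 and CH2OH on C3, as a ring-contracted flavanone. The CH2OH carbon is the former C4 carbonyl carbon and C3a the former C4a. Photolysis of the enantiopure 3-diazoflavanone 8 in methanol loses N2 and moves C4a of ring B from C4 to C3 (new C3–C3a bond, pyranone to dihydrofuran). Protonation of the ketene–methanol adduct opposite ring A then sets C3 cis to C2, as the (2S,3S) target demands. Compound 8 is a 6-bromo-8-methoxyflavanone bearing =N2 at C3, its C2 set by catalytic arylation of a chromone. The bromide later becomes the aldehyde that carries the furofuran.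

Key step: step 5

**Labels.**
- Ring A is the guaiacyl ring on C2, ring B the benzo ring, ring C is O1–C2–C3–C3a–C7a, and rings D and E are the two tetrahydrofurans of the furofuran.
- C7/C8/C9 is the furofuran half bound to ring B; C7'/C8'/C9' is the syringyl half.
- ArB = (2S,3S)-2-[4-(benzyloxy)-3-methoxyphenyl]-3-{[(tert-butyldiphenylsilyl)oxy]methyl}-7-methoxy-2,3-dihydro-1-benzofuran-5-yl.
- ArS = 4-(benzyloxy)-3,5-dimethoxyphenyl.
- Men = (1R,2S,5R)-2-isopropyl-5-methylcyclohexyl.

**Stereochemical reading of the target.**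
- C2 is S and C3 is S, so ring A and CH2OH are cis on ring C.
- C7 S, C8 R, C7' S, C8' R: a cis-fused furofuran with both aryl groups exo.
- The cis arrangement on ring C is the less stable one. After step 5, therefore, no base able to exchange H3 of the ester and no acid able to ionise O1–C2 is used.
- The C2 descriptor runs S (6), R (8), S (11) without any change in space.

**Assumption.** The (R)-ligand is taken to give the 2S flavanone, by analogy with the (S)-ligand, which gives (R)-3-aryl-3-methylcyclohexanones by attack on the corresponding enone face. If the sense on chromones is opposite, the antipodal ligand is used and nothing else changes.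

## Route

Step 1
Reactants: 1 1-(2-hydroxy-3-methoxyphenyl)ethanone
Product: 2 1-(5-bromo-2-hydroxy-3-methoxyphenyl)ethanone
Conditions: NBS, MeCN, 0 °C to rt
Reagents that add atoms: N-bromosuccinimide, O=C1CCC(=O)N1Br
Why: Electrophilic aromatic bromination directed by the free phenol, whose two ortho positions are blocked by the acetyl and methoxy groups, so that only the para position C5 is attacked, as in the familiar bromination of o-vanillin.

Step 2
Reactants: 2 1-(5-bromo-2-hydroxy-3-methoxyphenyl)ethanone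
Product: 4 6-bromo-8-methoxy-4H-chromen-4-one, via enaminone 3 (not isolated)
Conditions: Me2NCH(OMe)2, toluene, 100 °C; concentrate; conc. HCl, CH2Cl2, 40 °C
Reagents that add atoms: N,N-dimethylformamide dimethyl acetal, COC(OC)N(C)C
Why: Enaminone route to chromones: the amide acetal condenses with the acetyl CH3 group to give 3, and acid then promotes addition of the phenol oxygen to the β-carbon with loss of dimethylamine, which closes the pyranone and leaves C2 and C3 unsubstituted.

Step 3
Reactants: 4 6-bromo-8-methoxy-4H-chromen-4-one; 5 [4-(benzyloxy)-3-methoxyphenyl]boronic acid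
Product: 6 (2S)-2-[4-(benzyloxy)-3-methoxyphenyl]-6-bromo-8-methoxychroman-4-one
Conditions: Pd(OCOCF3)2 (5 mol %), (R)-4-tert-butyl-2-(pyridin-2-yl)-4,5-dihydrooxazole (6 mol %), NH4PF6 (30 mol %), H2O (5 equiv), ClCH2CH2Cl, 60 °C
Reagents that add atoms: none
Why: Enantioselective conjugate addition of an arylboronic acid to a chromone with a cationic divalent palladium pyridine-oxazoline catalyst: after transmetalation the aryl group is delivered to one face of the flat C2=C3 bond under control of the tert-butyl group of the ligand, which sets C2 as S, and protonolysis of the palladium enolate closes a cycle that never passes through zerovalent palladium, so the C–Br bond stays intact.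

Step 4
Reactants: 6 (2S)-2-[4-(benzyloxy)-3-methoxyphenyl]-6-bromo-8-methoxychroman-4-one
Product: 8 (2R)-2-[4-(benzyloxy)-3-methoxyphenyl]-6-bromo-3-diazo-8-methoxychroman-4-one, via 3-trifluoroacetylflavanone 7 (not isolated)
Conditions: LiN(SiMe3)2, THF, −78 °C, 15 min; CF3CO2CH2CF3, −78 °C, 10 min; AcOH; crude 7, 4-AcNHC6H4SO2N3, Et3N, H2O (1 equiv), MeCN, 0 °C
Reagents that add atoms: 4-acetamidobenzenesulfonyl azide, CC(=O)Nc1ccc(cc1)S(=O)(=O)N=[N+]=[N-]; 2,2,2-trifluoroethyl trifluoroacetate, O=C(OCC(F)(F)F)C(F)(F)F (its CF3CO group stays in 7 only)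
Why: Detrifluoroacetylative diazo transfer (Regitz type): the kinetic lithium enolate is trifluoroacetylated at C3 within minutes at −78 °C, and the acidic 1,3-diketone 7 then accepts N2 from the sulfonyl azide under Et3N and sheds the CF3CO group as the N-sulfonylamide, so that the strongly basic enolate, which could open the O1–C2 bond by E1cB elimination, lives only briefly and cold and C2 keeps its arrangement in space.

Step 5
Reactants: 8 (2R)-2-[4-(benzyloxy)-3-methoxyphenyl]-6-bromo-3-diazo-8-methoxychroman-4-one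
Product: 11 methyl (2S,3R)-2-[4-(benzyloxy)-3-methoxyphenyl]-5-bromo-7-methoxy-2,3-dihydro-1-benzofuran-3-carboxylate (2,3-cis), via ketene 9 (not isolated), via ester enol 10 (not isolated)
Conditions: hν (365 nm LED, borosilicate vessel), MeOH–THF 4:1, 0.01 M, −20 °C, argon
Reagents that add atoms: methanol, CO
Why: Excitation of 8, in which the ring holds C4=O and C3=N2 s-Z, expels N2 while the C4–C4a bond shifts to C3 in the same event, so that ketene 9 forms without a long-lived carbene; methanol adds to 9 to give ester enol 10, which is protonated at C3. The closest known reaction type is the photochemical Wolff ring contraction of benzo-fused cyclic α-diazoketones (2-diazo-1-tetralones to indane-1-carboxylates, 2-diazo-1-indanones to benzocyclobutenecarboxylates) with kinetic protonation of the ketene adduct. Ring C is closed by a 1,2-shift of the ring B carbon C4a, that is by contraction of the six-membered pyranone to the five-membered dihydrofuran through the new C3–C3a bond, and not by cyclisation of an open chain, while O1–C2 and C2–C3 are carried over unchanged. The new stereocentre C3 is controlled by C2: allylic 1,3-strain with the exocyclic C=C(OH)OMe unit turns ring A pseudo-axial, ring A then covers one face of the flat enol, and the proton arrives from the other face, which places the ester cis to ring A (2S,3R) as the kinetic, less stable epimer. The step needs migration of C4a to win over the 1,2-shift of H2 to C3, which is secured by the locked s-Z geometry and by direct singlet excitation without sensitiser, and it needs facial selectivity in the protonation, which is secured by ring A as described and helped by the low temperature. Light of 365 nm is absorbed only by the diazoketone, so the C–Br bond, the benzyl ether and product 11 are not excited, and neutral methanol does not exchange H3.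

Step 6
Reactants: 11 methyl (2S,3R)-2-[4-(benzyloxy)-3-methoxyphenyl]-5-bromo-7-methoxy-2,3-dihydro-1-benzofuran-3-carboxylate
Product: 12 [(2S,3S)-2-[4-(benzyloxy)-3-methoxyphenyl]-5-bromo-7-methoxy-2,3-dihydro-1-benzofuran-3-yl]methanol (2,3-cis)
Conditions: i-Bu2AlH (3 equiv), CH2Cl2, −78 to −20 °C; aq potassium sodium tartrate
Reagents that add atoms: none
Why: Reduction of the ester to the primary alcohol with a Lewis acidic, non-basic aluminium hydride at low temperature, chosen because H3 of the cis ester and of the transient aldehyde is acidic and alkoxide-generating hydrides could epimerise C3 to the trans series; no stereocentre is touched and the aryl bromide and benzyl ether are inert.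

Step 7
Reactants: 12 [(2S,3S)-2-[4-(benzyloxy)-3-methoxyphenyl]-5-bromo-7-methoxy-2,3-dihydro-1-benzofuran-3-yl]methanol
Product: 13 ArB–Br, the tert-butyldiphenylsilyl ether of 12
Conditions: t-BuPh2SiCl, imidazole, DMF, rt
Reagents that add atoms: tert-butyl(chloro)diphenylsilane, CC(C)(C)[Si](Cl)(c1ccccc1)c1ccccc1
Why: Imidazole-promoted silylation of the only hydroxyl group; the tert-butyldiphenylsilyl ether withstands the organolithium, amide base, hydride and sulfonylation steps that follow and keeps this primary alcohol out of the later mesylation.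

Step 8
Reactants: 13 ArB–Br
Product: 15 ArB–CHO, via aryllithium 14 (not isolated)
Conditions: n-BuLi (1.05 equiv), THF, −78 °C; DMF, −78 °C to 0 °C; AcOH, H2O
Reagents that add atoms: N,N-dimethylformamide, CN(C)C=O; n-butyllithium, [Li]CCCC (lithium in 14 only)
Why: Bromine–lithium exchange followed by formylation with DMF (Bouveault aldehyde synthesis); at −78 °C the exchange is much faster than deprotonation at the benzylic positions, so C2 and C3 are not disturbed.

Step 9
Reactants: 16 syringaldehyde
Product: 17 4-(benzyloxy)-3,5-dimethoxybenzaldehyde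
Conditions: BnBr, K2CO3, DMF, 50 °C
Reagents that add atoms: benzyl bromide, BrCc1ccccc1
Why: Williamson etherification of the hindered but acidic syringyl phenol, needed because the next steps use organolithium bases.

Step 10
Reactants: 17 4-(benzyloxy)-3,5-dimethoxybenzaldehyde
Product: 18 2-(ArS)-1,3-dithiane
Conditions: HS(CH2)3SH, BF3·OEt2 (cat.), CH2Cl2, 0 °C to rt
Reagents that add atoms: propane-1,3-dithiol, SCCCS
Why: Lewis acid-catalysed dithioacetalisation of the aldehyde, which provides the acyl anion equivalent for Corey–Seebach umpolung.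

Step 11
Reactants: 18 2-(ArS)-1,3-dithiane; 19 (5R)-5-(Men-oxy)furan-2(5H)-one
Product: 22 (4R,5R)-4-[2-(ArS)-1,3-dithian-2-yl]-5-(Men-oxy)dihydrofuran-2(3H)-one, via lithiodithiane 20 (not isolated), via lithium enolate 21 (not isolated)
Conditions: n-BuLi, THF, −78 to −30 °C; 19, −78 °C; AcOH, −78 °C
Reagents that add atoms: n-butyllithium, [Li]CCCC (lithium in 20 and 21 only)
Why: Corey–Seebach umpolung and Michael addition: the soft 2-aryl-2-lithiodithiane adds 1,4 to the butenolide from the face opposite the menthyloxy group on C5, which sets the future C8' (4R in the lactone), and protonation of enolate 21 gives the trans-4,5-disubstituted lactone.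

Step 12
Reactants: 22 (4R,5R)-4-[2-(ArS)-1,3-dithian-2-yl]-5-(Men-oxy)dihydrofuran-2(3H)-one; 15 ArB–CHO
Product: 24 (3S,4R,5R)-3-[(S)-ArB(hydroxy)methyl]-4-[2-(ArS)-1,3-dithian-2-yl]-5-(Men-oxy)dihydrofuran-2(3H)-one, via potassium enolate 23 (not isolated)
Conditions: KN(SiMe3)2, THF, −78 °C; 15, −78 °C; AcOH, −78 °C
Reagents that add atoms: potassium bis(trimethylsilyl)amide, [K]N([Si](C)(C)C)[Si](C)(C)C (potassium in 23 only)
Why: Aldol addition of a lactone enolate: the aldehyde reaches C3 anti to the bulky dithianyl group on C4, which sets C8, and the weakly coordinating potassium ion favours an open antiperiplanar transition state, the known erythro-selective behaviour of potassium enolates of β-substituted butyrolactones with aromatic aldehydes, giving the syn 7S carbinol that an exo aryl group requires, whereas a closed Zimmerman–Traxler chair of this ring-locked E(O)-enolate (lithium) would favour the anti epimer; the cold AcOH quench forestalls retro-aldol equilibration.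

Step 13
Reactants: 24 the aldol adduct
Product: 25 (2R,3R)-2-[(S)-ArB(hydroxy)methyl]-3-[2-(ArS)-1,3-dithian-2-yl]butane-1,4-diol
Conditions: LiAlH4 (excess), THF, −20 °C to rt, inverse addition
Reagents that add atoms: none
Why: Exhaustive LiAlH4 reduction: the lactone carbonyl gives C9H2OH and the liberated hemiacetal alkoxide at C9' collapses with loss of menthoxide to an aldehyde that is reduced as well, so that auxiliary removal and formation of the 1,4-diol occur in one operation without touching C7, C8 or C8', while inverse addition at low temperature lets reduction outrun retro-aldol cleavage.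

Step 14
Reactants: 25 the dithianyl triol
Product: 26 (2R,3R,4S)-4-ArB-4-hydroxy-2,3-bis(hydroxymethyl)-1-(ArS)butan-1-one
Conditions: MeI (excess), CaCO3, MeCN–H2O 9:1, 40 °C
Reagents that add atoms: water, O
Why: Alkylative hydrolysis of the dithiane: S-methylation turns sulfur into a leaving group, the aryl-stabilised thionium ion is captured by water, and CaCO3 keeps the medium neutral so that neither the benzylic alcohol at C7 nor the O1–C2 bond is ionised.

Step 15
Reactants: 26 the keto triol
Product: 27 (1S,2R,3R,4S)-1-ArB-4-(ArS)-2,3-bis(hydroxymethyl)butane-1,4-diol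
Conditions: Zn(BH4)2, Et2O–THF, −20 to 0 °C
Reagents that add atoms: none
Why: Diastereoselective hydride reduction of the aryl ketone: the zinc chelate between C7'=O and the C9' hydroxyl and the Felkin–Anh model with C8 as the large substituent expose the same carbonyl face, so that hydride should give the 7'S carbinol, syn to C8, which is the one required for an exo syringyl group.

Step 16
Reactants: 27 the tetraol
Product: 29 (1S,3aR,4S,6aR)-1-ArB-4-(ArS)tetrahydro-1H,3H-furo[3,4-c]furan, via bis-mesylate 28 (not isolated)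
Conditions: MsCl (2.2 equiv), pyridine, 0 °C to rt
Reagents that add atoms: methanesulfonyl chloride, CS(=O)(=O)Cl (its atoms stay in 28 only and leave again on ring closure)
Why: Selective sulfonylation of the two primary hydroxyl groups followed by a double intramolecular Williamson etherification (two 5-exo-tet closures, O7 onto C9' and O7' onto C9): the C7–O and C7'–O bonds are never broken, so both benzylic configurations are retained, the 8R,8'R backbone enforces the cis ring fusion with both aryl groups exo, and the basic medium protects the acid-sensitive ring C.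

Step 17
Reactants: 29 the silylated furofuran
Product: 30 [(2S,3S)-2-[4-(benzyloxy)-3-methoxyphenyl]-5-[(1S,3aR,4S,6aR)-4-(ArS)tetrahydro-1H,3H-furo[3,4-c]furan-1-yl]-7-methoxy-2,3-dihydro-1-benzofuran-3-yl]methanol
Conditions: Bu4NF, THF, rt
Reagents that add atoms: none
Why: Fluoride-induced cleavage of the silyl ether, driven by the strong Si–F bond, under conditions to which the benzyl ethers, the furofuran and ring C are inert.

Step 18
Reactants: 30 the bis(benzyl ether)
Product: 31 the target, 4-[(1S,3aR,4S,6aR)-4-{(2S,3S)-2-(4-hydroxy-3-methoxyphenyl)-3-(hydroxymethyl)-7-methoxy-2,3-dihydro-1-benzofuran-5-yl}tetrahydro-1H,3H-furo[3,4-c]furan-1-yl]-2,6-dimethoxyphenol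
Conditions: H2 (1 atm), 10% Pd/C, EtOAc–EtOH, rt, stopped at consumption of 30
Reagents that add atoms: none
Why: Catalytic hydrogenolysis of the two primary benzyl aryl ethers, which are cleaved much faster than the hindered secondary benzylic C–O bonds of rings C, D and E, so that stopping after uptake of two equivalents of H2 under neutral conditions should release both phenols without ring opening or epimerisation.

## Compound list

1 | 1-(2-hydroxy-3-methoxyphenyl)ethanone | CC(=O)c1cccc(OC)c1O | starting material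
2 | 1-(5-bromo-2-hydroxy-3-methoxyphenyl)ethanone | CC(=O)c1cc(Br)cc(OC)c1O | intermediate
3 | (E)-1-(5-bromo-2-hydroxy-3-methoxyphenyl)-3-(dimethylamino)prop-2-en-1-one | CN(C)/C=C/C(=O)c1cc(Br)cc(OC)c1O | intermediate
4 | 6-bromo-8-methoxy-4H-chromen-4-one | COc1cc(Br)cc2c(=O)ccoc12 | intermediate
5 | [4-(benzyloxy)-3-methoxyphenyl]boronic acid | COc1cc(B(O)O)ccc1OCc1ccccc1 | starting material
6 | (2S)-2-[4-(benzyloxy)-3-methoxyphenyl]-6-bromo-8-methoxychroman-4-one | COc1cc([C@H]2Oc3c(OC)cc(Br)cc3C(=O)C2)ccc1OCc1ccccc1 | intermediate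
7 | (2S)-2-[4-(benzyloxy)-3-methoxyphenyl]-6-bromo-8-methoxy-3-(trifluoroacetyl)chroman-4-one (C3 enolisable, not defined) | COc1cc([C@H]2Oc3c(OC)cc(Br)cc3C(=O)C2C(=O)C(F)(F)F)ccc1OCc1ccccc1 | intermediate
8 | (2R)-2-[4-(benzyloxy)-3-methoxyphenyl]-6-bromo-3-diazo-8-methoxychroman-4-one | COc1cc([C@H]2Oc3c(OC)cc(Br)cc3C(=O)C2=[N+]=[N-])ccc1OCc1ccccc1 | intermediate
9 | [(2R)-2-[4-(benzyloxy)-3-methoxyphenyl]-5-bromo-7-methoxy-1-benzofuran-3(2H)-ylidene]methanone (ketene) | COc1cc([C@H]2Oc3c(OC)cc(Br)cc3C2=C=O)ccc1OCc1ccccc1 | intermediate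
10 | (2R)-2-[4-(benzyloxy)-3-methoxyphenyl]-5-bromo-3-[hydroxy(methoxy)methylidene]-7-methoxy-2,3-dihydro-1-benzofuran (ester enol, C=C geometry not defined) | COc1cc([C@H]2Oc3c(OC)cc(Br)cc3C2=C(O)OC)ccc1OCc1ccccc1 | intermediate
11 | methyl (2S,3R)-2-[4-(benzyloxy)-3-methoxyphenyl]-5-bromo-7-methoxy-2,3-dihydro-1-benzofuran-3-carboxylate (cis) | COc1cc([C@H]2Oc3c(OC)cc(Br)cc3[C@H]2C(=O)OC)ccc1OCc1ccccc1 | intermediate
12 | [(2S,3S)-2-[4-(benzyloxy)-3-methoxyphenyl]-5-bromo-7-methoxy-2,3-dihydro-1-benzofuran-3-yl]methanol (cis) | COc1cc([C@H]2Oc3c(OC)cc(Br)cc3[C@H]2CO)ccc1OCc1ccccc1 | intermediate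
13 | ArB–Br, tert-butyldiphenylsilyl ether of 12 | COc1cc([C@H]2Oc3c(OC)cc(Br)cc3[C@H]2CO[Si](c2ccccc2)(c2ccccc2)C(C)(C)C)ccc1OCc1ccccc1 | intermediate
14 | ArB–Li | COc1cc([C@H]2Oc3c(OC)cc([Li])cc3[C@H]2CO[Si](c2ccccc2)(c2ccccc2)C(C)(C)C)ccc1OCc1ccccc1 | intermediate
15 | ArB–CHO | COc1cc([C@H]2Oc3c(OC)cc(C=O)cc3[C@H]2CO[Si](c2ccccc2)(c2ccccc2)C(C)(C)C)ccc1OCc1ccccc1 | intermediate
16 | syringaldehyde | COc1cc(C=O)cc(OC)c1O | starting material
17 | 4-(benzyloxy)-3,5-dimethoxybenzaldehyde | COc1cc(C=O)cc(OC)c1OCc1ccccc1 | intermediate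
18 | 2-[4-(benzyloxy)-3,5-dimethoxyphenyl]-1,3-dithiane | COc1cc(C2SCCCS2)cc(OC)c1OCc1ccccc1 | intermediate
19 | (5R)-5-[(1R,2S,5R)-menthyloxy]furan-2(5H)-one | O=C1O[C@@H](O[C@@H]2C[C@H](C)CC[C@H]2C(C)C)C=C1 | starting material
20 | 2-lithio-2-[4-(benzyloxy)-3,5-dimethoxyphenyl]-1,3-dithiane | COc1cc(C2([Li])SCCCS2)cc(OC)c1OCc1ccccc1 | intermediate
21 | lithium enolate of 22 | [Li]OC1=C[C@@H](C2(SCCCS2)c2cc(OC)c(OCc3ccccc3)c(OC)c2)[C@H](O[C@@H]2C[C@H](C)CC[C@H]2C(C)C)O1 | intermediate
22 | (4R,5R)-4-[2-(ArS)-1,3-dithian-2-yl]-5-(Men-oxy)dihydrofuran-2(3H)-one | O=C1C[C@@H](C2(SCCCS2)c2cc(OC)c(OCc3ccccc3)c(OC)c2)[C@H](O[C@@H]2C[C@H](C)CC[C@H]2C(C)C)O1 | intermediate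
23 | potassium enolate of 22 | [K]OC1=C[C@@H](C2(SCCCS2)c2cc(OC)c(OCc3ccccc3)c(OC)c2)[C@H](O[C@@H]2C[C@H](C)CC[C@H]2C(C)C)O1 | intermediate
24 | (3S,4R,5R)-3-[(S)-ArB(hydroxy)methyl]-4-[2-(ArS)-1,3-dithian-2-yl]-5-(Men-oxy)dihydrofuran-2(3H)-one | COc1cc([C@H]2Oc3c(OC)cc([C@@H](O)[C@H]4C(=O)O[C@@H](O[C@@H]5C[C@H](C)CC[C@H]5C(C)C)[C@@H]4C6(SCCCS6)c7cc(OC)c(OCc8ccccc8)c(OC)c7)cc3[C@H]2CO[Si](c2ccccc2)(c2ccccc2)C(C)(C)C)ccc1OCc1ccccc1 | intermediate
25 | (2R,3R)-2-[(S)-ArB(hydroxy)methyl]-3-[2-(ArS)-1,3-dithian-2-yl]butane-1,4-diol | COc1cc([C@H]2Oc3c(OC)cc([C@@H](O)[C@@H](CO)[C@H](CO)C4(SCCCS4)c5cc(OC)c(OCc6ccccc6)c(OC)c5)cc3[C@H]2CO[Si](c2ccccc2)(c2ccccc2)C(C)(C)C)ccc1OCc1ccccc1 | intermediate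
26 | (2R,3R,4S)-4-ArB-4-hydroxy-2,3-bis(hydroxymethyl)-1-(ArS)butan-1-one | COc1cc([C@H]2Oc3c(OC)cc([C@@H](O)[C@@H](CO)[C@H](CO)C(=O)c4cc(OC)c(OCc5ccccc5)c(OC)c4)cc3[C@H]2CO[Si](c2ccccc2)(c2ccccc2)C(C)(C)C)ccc1OCc1ccccc1 | intermediate
27 | (1S,2R,3R,4S)-1-ArB-4-(ArS)-2,3-bis(hydroxymethyl)butane-1,4-diol | COc1cc([C@H]2Oc3c(OC)cc([C@@H](O)[C@@H](CO)[C@H](CO)[C@H](O)c4cc(OC)c(OCc5ccccc5)c(OC)c4)cc3[C@H]2CO[Si](c2ccccc2)(c2ccccc2)C(C)(C)C)ccc1OCc1ccccc1 | intermediate
28 | (2R,3R)-2-[(S)-ArB(hydroxy)methyl]-3-[(S)-ArS(hydroxy)methyl]butane-1,4-diyl dimethanesulfonate | COc1cc([C@H]2Oc3c(OC)cc([C@@H](O)[C@@H](COS(C)(=O)=O)[C@H](COS(C)(=O)=O)[C@H](O)c4cc(OC)c(OCc5ccccc5)c(OC)c4)cc3[C@H]2CO[Si](c2ccccc2)(c2ccccc2)C(C)(C)C)ccc1OCc1ccccc1 | intermediate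
29 | (1S,3aR,4S,6aR)-1-ArB-4-(ArS)tetrahydro-1H,3H-furo[3,4-c]furan | COc1cc([C@H]2Oc3c(OC)cc([C@H]4OC[C@H]5[C@@H]4CO[C@@H]5c4cc(OC)c(OCc5ccccc5)c(OC)c4)cc3[C@H]2CO[Si](c2ccccc2)(c2ccccc2)C(C)(C)C)ccc1OCc1ccccc1 | intermediate
30 | desilylated bis(benzyl ether) of the target | COc1cc([C@H]2Oc3c(OC)cc([C@H]4OC[C@H]5[C@@H]4CO[C@@H]5c4cc(OC)c(OCc5ccccc5)c(OC)c4)cc3[C@H]2CO)ccc1OCc1ccccc1 | intermediate
31 | CNP0126146.1 | COc1cc([C@H]2Oc3c(OC)cc([C@H]4OC[C@H]5[C@@H]4CO[C@@H]5c4cc(OC)c(O)c(OC)c4)cc3[C@H]2CO)ccc1O | target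

## Step count

Total step count: 18. Longest linear sequence: 15 (steps 1–8, then 12–18).

## Steps most likely to fail

**1. Step 5.** The 1,2-shift of H2 to C3 may compete with migration of C4a. Proton delivery to the enol may reach both faces, or the cis ester may epimerise on handling.

The fallback sets out from 2 and returns at 11. It builds ring C by forming the C2–C3 bond instead of contracting a ring.
- Compound 2 is O-alkylated with 4-(benzyloxy)-3-methoxybenzyl chloride (K2CO3, DMF) to the aryl benzyl ether ketone F1.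
- Riley oxidation (SeO2, pyridine, 100 °C) gives the arylglyoxylic acid F2.
- MeI and K2CO3 give its methyl ester F3.
- TsNHNH2 in MeOH gives the tosylhydrazone F4.
- Et3N in CH2Cl2 (Bamford–Stevens elimination) gives the methyl aryldiazoacetate F5.
- Dirhodium tetrakis[N-phthaloyl-(R)-tert-leucinate], Rh2(R-PTTL)4, or its antipode, whichever correlates with the (2S,3R) series, is used in toluene at −60 °C. It inserts the donor/acceptor carbene into the benzylic O–CH2 group. This 1,5 C–H insertion is a reaction type known to give cis-2-aryl-2,3-dihydrobenzofuran-3-carboxylates enantioselectively, here 11.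

**2. Step 4.** Reversible E1cB opening of the O1–C2 bond at the enolate or diketonate stage may erode the enantiopurity at C2 or divert material to the open chain.

The fallback sets out from 6 and returns at 7. It avoids any metal enolate.
- Soft enolisation with Me3SiOSO2CF3 and Et3N in CH2Cl2 at 0 °C gives the trimethylsilyl enol ether F6.
- F6 is C-acylated with (CF3CO)2O in CH2Cl2 at −20 °C (acylation of a ketone silyl enol ether to a 1,3-diketone) to give 7.
- The diazo transfer half of step 4 follows unchanged.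

**3. Step 12.** Leakage through a closed transition state, or retro-aldol equilibration of the aldolate, may lower the selectivity at the carbinol carbon C7. Ring closure with retention would then carry that loss into an endo aryl group.

The fallback sets out from 22 (with 15) and returns at 24. It makes the aldol selectivity irrelevant.
- The lithium enolate (LiN(i-Pr)2, THF, −78 °C) is combined with 15 to give 24 together with the 7R carbinol epimer F7.
- The mixture is oxidised (Parikh–Doering, SO3·pyridine, DMSO, Et3N) to the single β-keto lactone F8.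
- Chelation-controlled reduction with Zn(BH4)2 in Et2O at −78 °C delivers hydride to the ketone face on the side of H8, away from C8'. This is the known syn-selective reduction of α-substituted β-keto esters and gives 24.

Further compounds
F1 | step 5 | 1-(2-{[4-(benzyloxy)-3-methoxybenzyl]oxy}-5-bromo-3-methoxyphenyl)ethanone | CC(=O)c1cc(Br)cc(OC)c1OCc1ccc(OCc2ccccc2)c(OC)c1
F2 | step 5 | (2-{[4-(benzyloxy)-3-methoxybenzyl]oxy}-5-bromo-3-methoxyphenyl)(oxo)acetic acid | OC(=O)C(=O)c1cc(Br)cc(OC)c1OCc1ccc(OCc2ccccc2)c(OC)c1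
F3 | step 5 | methyl (2-{[4-(benzyloxy)-3-methoxybenzyl]oxy}-5-bromo-3-methoxyphenyl)(oxo)acetate | COC(=O)C(=O)c1cc(Br)cc(OC)c1OCc1ccc(OCc2ccccc2)c(OC)c1
F4 | step 5 | tosylhydrazone of F3 (C=N geometry not defined) | COC(=O)C(=NNS(=O)(=O)c1ccc(C)cc1)c1cc(Br)cc(OC)c1OCc1ccc(OCc2ccccc2)c(OC)c1
F5 | step 5 | methyl (2-{[4-(benzyloxy)-3-methoxybenzyl]oxy}-5-bromo-3-methoxyphenyl)(diazo)acetate | COC(=O)C(=[N+]=[N-])c1cc(Br)cc(OC)c1OCc1ccc(OCc2ccccc2)c(OC)c1
F6 | step 4 | {[(2S)-2-[4-(benzyloxy)-3-methoxyphenyl]-6-bromo-8-methoxy-2H-chromen-4-yl]oxy}trimethylsilane | COc1cc([C@H]2Oc3c(OC)cc(Br)cc3C(O[Si](C)(C)C)=C2)ccc1OCc1ccccc1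
F7 | step 12 | (3S,4R,5R)-3-[(R)-ArB(hydroxy)methyl]-4-[2-(ArS)-1,3-dithian-2-yl]-5-(Men-oxy)dihydrofuran-2(3H)-one | COc1cc([C@H]2Oc3c(OC)cc([C@H](O)[C@H]4C(=O)O[C@@H](O[C@@H]5C[C@H](C)CC[C@H]5C(C)C)[C@@H]4C6(SCCCS6)c7cc(OC)c(OCc8ccccc8)c(OC)c7)cc3[C@H]2CO[Si](c2ccccc2)(c2ccccc2)C(C)(C)C)ccc1OCc1ccccc1
F8 | step 12 | (3S,4R,5R)-3-(ArB-carbonyl)-4-[2-(ArS)-1,3-dithian-2-yl]-5-(Men-oxy)dihydrofuran-2(3H)-one | COc1cc([C@H]2Oc3c(OC)cc(C(=O)[C@H]4C(=O)O[C@@H](O[C@@H]5C[C@H](C)CC[C@H]5C(C)C)[C@@H]4C6(SCCCS6)c7cc(OC)c(OCc8ccccc8)c(OC)c7)cc3[C@H]2CO[Si](c2ccccc2)(c2ccccc2)C(C)(C)C)ccc1OCc1ccccc1
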